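Ring B is cut into a four-carbon and a two-carbon piece: 3-ethoxy-4,4-dimethylcyclobutenone and the alkyne of a ring A arylmethyl ynol ether. Heating merges them through a vinylketene cascade that makes both new C–C bonds and closes the six-membered ring in one operation. The step exploits ring B's quaternary C(CH3)2 carbon and its three oxygens on alternate ring carbons, the CH2Ar-bearing carbon lying between two of them. Lacking hydrogen, the quaternary carbon stops the cascade at the dienone. The precursor is fully substituted ring A as its diacetate carrying CH2–C≡C–OCH3. Methyl rather than ethyl sits on the alkyne oxygen because ethyl ynol ethers shed ethene below the annulation temperature.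

Key step: step 9

Remark: compounds 20–22 are enolised β-triketones. Each SMILES shows one tautomer of an equilibrating set, and the target has no stereocentre and no stereogenic double bond.

Step 1
Reactants: 1 2-methylpropanoyl chloride; 2 ethoxyacetylene
Product: 4 3-ethoxy-4,4-dimethylcyclobut-2-en-1-one, via dimethylketene 3 (not isolated)
Conditions: Et3N (1.2 equiv), Et2O, 0 °C to reflux
Reagents that add atoms: none
Why: Et3N dehydrochlorinates 1 to dimethylketene 3, which is trapped in a ketene–alkyne [2+2] cycloaddition whose regiochemistry follows from attack of the nucleophilic terminal carbon of the ynol ether on the ketene carbonyl carbon.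

Step 2
Reactants: 5 2-chloro-1,1-dimethoxyethane
Product: 7 tributyl(methoxyethynyl)stannane, via lithium methoxyacetylide 6 (not isolated)
Conditions: lithium diethylamide (3.1 equiv, from Et2NH and n-BuLi), THF, 0 °C; then Bu3SnCl, −78 °C to rt; cold water wash, distillation
Reagents that add atoms: tributyltin chloride, CCCC[Sn](Cl)(CCCC)CCCC
Why: Successive amide-induced eliminations of HCl and methanol followed by deprotonation are the standard in situ entry to lithium methoxyacetylide 6, and its stannylation by Bu3SnCl is a plain salt metathesis that gives a distillable, amine-free alkynyl donor.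

Step 3
Reactants: 8 2-methylbenzene-1,3,5-triol (2-methylphloroglucinol); 9 butanoyl chloride
Product: 10 1-(2,4,6-trihydroxy-3-methylphenyl)butan-1-one
Conditions: AlCl3 (4 equiv), CH2Cl2/PhNO2, 0 to 45 °C; then ice/aq HCl
Reagents that add atoms: none
Why: Friedel–Crafts acylation of a phloroglucinol, in which the two open ring positions of 8 are equivalent and the first acyl group, chelated to AlCl3, shuts down a second acylation.

Step 4
Reactants: 10 1-(2,4,6-trihydroxy-3-methylphenyl)butan-1-one
Product: 11 1-(2,6-dihydroxy-4-methoxy-3-methylphenyl)butan-1-one (aspidinol)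
Conditions: Me2SO4 (1.0 equiv), K2CO3 (1.0 equiv), acetone, rt to reflux
Reagents that add atoms: dimethyl sulfate, COS(=O)(=O)OC
Why: Williamson-type O-methylation with one equivalent of a hard electrophile goes to the 4-hydroxyl, which is para to the ketone, the most acidic of the three, and the only one not flanking the carbonyl group that ties up the 2- and 6-hydroxyls by hydrogen bonding.

Step 5
Reactants: 11 1-(2,6-dihydroxy-4-methoxy-3-methylphenyl)butan-1-one
Product: 12 1-{3-[(dimethylamino)methyl]-2,6-dihydroxy-4-methoxy-5-methylphenyl}butan-1-one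
Conditions: aq CH2O and aq Me2NH (premixed, 1.5 equiv each), EtOH, 0 °C to rt
Reagents that add atoms: formaldehyde, C=O; dimethylamine, CNC
Why: Mannich aminomethylation can only strike the single unsubstituted, strongly activated ring carbon, and premixing amine and formaldehyde at low temperature keeps free formaldehyde from bridging two arenes.

Step 6
Reactants: 12 1-{3-[(dimethylamino)methyl]-2,6-dihydroxy-4-methoxy-5-methylphenyl}butan-1-one
Product: 13 4-(acetoxymethyl)-2-butanoyl-5-methoxy-6-methyl-1,3-phenylene diacetate
Conditions: Ac2O (neat), 100 °C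
Reagents that add atoms: acetic anhydride, CC(=O)OC(C)=O
Why: Acetolysis of a phenolic Mannich base, in which N-acetylation turns the amine into a leaving group that acetate displaces at the electron-rich benzylic carbon while both phenols are esterified, and staying at 100 °C without added acetate salt avoids Kostanecki-type chromone formation.

Step 7
Reactants: 13 4-(acetoxymethyl)-2-butanoyl-5-methoxy-6-methyl-1,3-phenylene diacetate
Product: 14 4-(bromomethyl)-2-butanoyl-5-methoxy-6-methyl-1,3-phenylene diacetate
Conditions: HBr (33% in AcOH), CH2Cl2, 0 °C to rt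
Reagents that add atoms: hydrogen bromide, Br
Why: Acid-promoted SN1-like substitution exchanges only the benzylic acetate, whose cation is stabilised by the ortho methoxy group, whereas aryl acetates and the aryl methyl ether are inert to HBr in acetic acid at room temperature.

Step 8
Reactants: 14 4-(bromomethyl)-2-butanoyl-5-methoxy-6-methyl-1,3-phenylene diacetate; 7 tributyl(methoxyethynyl)stannane
Product: 15 2-butanoyl-5-methoxy-4-(3-methoxyprop-2-yn-1-yl)-6-methyl-1,3-phenylene diacetate
Conditions: Pd2(dba)3 (2.5 mol %), tri(2-furyl)phosphine (10 mol %), THF, 50 °C; chromatography on Et3N-deactivated silica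
Reagents that add atoms: none
Why: Stille coupling of a benzylic bromide with an alkynylstannane runs under neutral, base-free conditions that spare ketone, aryl acetates and the acid-sensitive ynol ether, and the weakly nucleophilic furylphosphine does not quaternise the bromide.

Step 9
Reactants: 15 2-butanoyl-5-methoxy-4-(3-methoxyprop-2-yn-1-yl)-6-methyl-1,3-phenylene diacetate; 4 3-ethoxy-4,4-dimethylcyclobut-2-en-1-one
Product: 19 2-butanoyl-4-[(4-ethoxy-2-methoxy-5,5-dimethyl-6-oxocyclohexa-1,3-dien-1-yl)methyl]-5-methoxy-6-methyl-1,3-phenylene diacetate, via vinylketene 16 (not isolated), via vinylcyclobutenone 17 (not isolated), via dienylketene 18 (not isolated)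
Conditions: 4 (2.5 equiv), dry degassed toluene (0.5 M), base-washed sealed tube, 135 °C
Reagents that add atoms: none
Why: Thermal 4π electrocyclic opening of 4 gives vinylketene 16, whose ketene C=C adds to the ynol ether in a [2+2] cycloaddition to give 17; reversible 4π opening of 17 delivers dienylketene 18, and ring B closes by a disrotatory 6π electrocyclisation in which the ketene carbon bonds to the C(CH3)2 terminus. This is the Danheiser annulation in its dienone-forming variant, known for 4,4-disubstituted cyclobutenones and alkoxyalkynes. The selectivity needed is regiochemical: the oxygen polarises the alkyne so that its nucleophilic CH2Ar-bearing carbon attacks the electrophilic ketene carbonyl carbon, which places that carbon next to the ring C=O and the OCH3-bearing carbon next to the ring CH. The quaternary carbon can only stem from C4 of 4 and, having no hydrogen, blocks tautomerisation to a phenol. No stereocentre survives, since the one in 17 is erased on ring opening. The methyl ynol ether has no β-hydrogen and cannot fragment by a retro-ene path at this temperature, the acetates keep phenols from trapping the ketenes, and the excess of 4 offsets loss of 16 by 1,5-hydrogen shift.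

Step 10
Reactants: 19 2-butanoyl-4-[(4-ethoxy-2-methoxy-5,5-dimethyl-6-oxocyclohexa-1,3-dien-1-yl)methyl]-5-methoxy-6-methyl-1,3-phenylene diacetate
Product: 20 2-butanoyl-4-[(2,4-dihydroxy-3,3-dimethyl-6-oxocyclohexa-1,4-dien-1-yl)methyl]-5-methoxy-6-methyl-1,3-phenylene diacetate
Conditions: 1 M aq HCl, THF, rt to 40 °C
Reagents that add atoms: water, O
Why: Acid-catalysed hydrolysis of vinylogous esters (protonation, addition of water, loss of alcohol) is much faster than hydrolysis of the hindered aryl acetates, which stay on and so block acid-induced cyclodehydration between a ring A phenol and a ring B enol.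

Step 11
Reactants: 20 2-butanoyl-4-[(2,4-dihydroxy-3,3-dimethyl-6-oxocyclohexa-1,4-dien-1-yl)methyl]-5-methoxy-6-methyl-1,3-phenylene diacetate
Product: 21 4-[(5-acetyl-2,4-dihydroxy-3,3-dimethyl-6-oxocyclohexa-1,4-dien-1-yl)methyl]-2-butanoyl-5-methoxy-6-methyl-1,3-phenylene diacetate
Conditions: Ac2O (1.3 equiv), Et3N (2.5 equiv), DMAP (0.3 equiv), CH2Cl2, 0 °C to rt; dilute acid wash
Reagents that add atoms: acetic anhydride, CC(=O)OC(C)=O
Why: O-acetylation followed by DMAP-mediated O-to-C acyl migration, the enol ester rearrangement used to make 2-acyl cyclic 1,3-diones and β-triketones, funnels the acetyl group to the only ring B carbon that still bears hydrogen because only there does a chelated, fully enolised triketone result, and any acetyl exchange with the aryl acetates is degenerate.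

Step 12
Reactants: 21 4-[(5-acetyl-2,4-dihydroxy-3,3-dimethyl-6-oxocyclohexa-1,4-dien-1-yl)methyl]-2-butanoyl-5-methoxy-6-methyl-1,3-phenylene diacetate
Product: 22 2-acetyl-6-[(3-butanoyl-2,4-dihydroxy-6-methoxy-5-methylphenyl)methyl]-3,5-dihydroxy-4,4-dimethylcyclohexa-2,5-dien-1-one (target)
Conditions: K2CO3 (4 equiv), MeOH, 0 °C to rt; then 1 M aq HCl to pH 3
Reagents that add atoms: none
Why: Base-catalysed transesterification (methanolysis) removes the two aryl acetates while ring B is shielded as its delocalised enolate, and low temperature with short contact time prevents base-induced scrambling of the methylene bridge.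

Compound list
1 | 2-methylpropanoyl chloride | CC(C)C(Cl)=O | starting material
2 | ethoxyacetylene | C#COCC | starting material
3 | dimethylketene | CC(C)=C=O | intermediate
4 | 3-ethoxy-4,4-dimethylcyclobut-2-en-1-one | CCOC1=CC(=O)C1(C)C | intermediate
5 | 2-chloro-1,1-dimethoxyethane (chloroacetaldehyde dimethyl acetal) | COC(CCl)OC | starting material
6 | lithium methoxyacetylide | [Li]C#COC | intermediate
7 | tributyl(methoxyethynyl)stannane | CCCC[Sn](CCCC)(CCCC)C#COC | intermediate
8 | 2-methylbenzene-1,3,5-triol | Cc1c(O)cc(O)cc1O | starting material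
9 | butanoyl chloride | CCCC(Cl)=O | starting material
10 | 1-(2,4,6-trihydroxy-3-methylphenyl)butan-1-one | CCCC(=O)c1c(O)c(C)c(O)cc1O | intermediate
11 | 1-(2,6-dihydroxy-4-methoxy-3-methylphenyl)butan-1-one | CCCC(=O)c1c(O)c(C)c(OC)cc1O | intermediate
12 | 1-{3-[(dimethylamino)methyl]-2,6-dihydroxy-4-methoxy-5-methylphenyl}butan-1-one | CCCC(=O)c1c(O)c(C)c(OC)c(CN(C)C)c1O | intermediate
13 | 4-(acetoxymethyl)-2-butanoyl-5-methoxy-6-methyl-1,3-phenylene diacetate | CCCC(=O)c1c(OC(C)=O)c(C)c(OC)c(COC(C)=O)c1OC(C)=O | intermediate
14 | 4-(bromomethyl)-2-butanoyl-5-methoxy-6-methyl-1,3-phenylene diacetate | CCCC(=O)c1c(OC(C)=O)c(C)c(OC)c(CBr)c1OC(C)=O | intermediate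
15 | 2-butanoyl-5-methoxy-4-(3-methoxyprop-2-yn-1-yl)-6-methyl-1,3-phenylene diacetate | CCCC(=O)c1c(OC(C)=O)c(C)c(OC)c(CC#COC)c1OC(C)=O | intermediate
16 | 3-ethoxy-4-methylpenta-1,3-dien-1-one (vinylketene) | CCOC(C=C=O)=C(C)C | intermediate
17 | 2-butanoyl-4-{[3-(1-ethoxy-2-methylprop-1-en-1-yl)-2-methoxy-4-oxocyclobut-1-en-1-yl]methyl}-5-methoxy-6-methyl-1,3-phenylene diacetate (racemic, transient stereocentre) | CCCC(=O)c1c(OC(C)=O)c(C)c(OC)c(CC2=C(OC)C(C(OCC)=C(C)C)C2=O)c1OC(C)=O | intermediate
18 | dienylketene: ring A diacetate–CH2–C(=C=O)–C(OCH3)=CH–C(OEt)=C(CH3)2, ketenyl and alkenyl carbons cis on the central double bond | CCCC(=O)c1c(OC(C)=O)c(C)c(OC)c(CC(=C=O)/C(OC)=C\C(OCC)=C(C)C)c1OC(C)=O | intermediate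
19 | 2-butanoyl-4-[(4-ethoxy-2-methoxy-5,5-dimethyl-6-oxocyclohexa-1,3-dien-1-yl)methyl]-5-methoxy-6-methyl-1,3-phenylene diacetate | CCCC(=O)c1c(OC(C)=O)c(C)c(OC)c(CC2=C(OC)C=C(OCC)C(C)(C)C2=O)c1OC(C)=O | intermediate
20 | 2-butanoyl-4-[(2,4-dihydroxy-3,3-dimethyl-6-oxocyclohexa-1,4-dien-1-yl)methyl]-5-methoxy-6-methyl-1,3-phenylene diacetate | CCCC(=O)c1c(OC(C)=O)c(C)c(OC)c(CC2=C(O)C(C)(C)C(O)=CC2=O)c1OC(C)=O | intermediate
21 | 4-[(5-acetyl-2,4-dihydroxy-3,3-dimethyl-6-oxocyclohexa-1,4-dien-1-yl)methyl]-2-butanoyl-5-methoxy-6-methyl-1,3-phenylene diacetate | CCCC(=O)c1c(OC(C)=O)c(C)c(OC)c(CC2=C(O)C(C)(C)C(O)=C(C(C)=O)C2=O)c1OC(C)=O | intermediate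
22 | 2-acetyl-6-[(3-butanoyl-2,4-dihydroxy-6-methoxy-5-methylphenyl)methyl]-3,5-dihydroxy-4,4-dimethylcyclohexa-2,5-dien-1-one | CCCC(=O)c1c(O)c(C)c(OC)c(CC2=C(O)C(C)(C)C(O)=C(C(C)=O)C2=O)c1O | target

Total step count: 12. Longest linear sequence: 10 steps (steps 3 to 12); steps 1 and 2 are side branches.

Steps most likely to fail

Step 9.
- **Risk:** Opening of the donor-stabilised cyclobutenone may be slower than loss of the vinylketene, either through a 1,5-hydrogen shift from its inward methyl group or through self-addition. Capture by the hindered alkyne may also lag, or the cascade may stall before the second ring opening.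
- **Fallback:** It sets out from 12 and rejoins the route at 22, building the methylene bridge by classical quinone methide chemistry instead of building ring B. Commercial 2,4,6-trihydroxyacetophenone is gem-dimethylated with dearomatisation (MeI, NaOMe, MeOH) to acetylfilicinic acid F1. Heating 12 with F1 in toluene at about 90 °C expels dimethylamine to give the ortho-quinone methide F2. F1 captures F2 at its only free ring carbon by conjugate addition, giving 22 directly. Self-coupling is excluded because ring A of 12 has no free position.

Step 8.
- **Risk:** Transmetalation from tin to the hindered benzylpalladium species may be slow. That would allow homocoupling of the bromide, quaternisation of the ligand, or hydration of the ynol ether during prolonged heating.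
- **Fallback:** It sets out from 7 and 14 and rejoins at 15, replacing the tin donor by a zinc acetylide (Negishi alkynylation). Tin–lithium exchange of 7 (n-BuLi, THF, −78 °C) regenerates 6. ZnCl2 converts 6 into methoxyethynylzinc chloride F3. F3 couples with 14 under PdCl2(DPEphos) at 0 °C to rt, where transmetalation is fast and no heating is needed; ketone and acetates tolerate the organozinc.

Step 11.
- **Risk:** Acyl transfer may stop at the enol acetate stage, or the acetyl group may shuttle between oxygens without settling on carbon.
- **Fallback:** It sets out from 20 and rejoins at 21, changing from nucleophilic catalysis to Lewis acid electrophilic acylation, the classical way of acylating filicinic acids. Ac2O and BF3·OEt2 (CH2Cl2, rt to 40 °C) acylate the free ring B carbon and hold the product as the difluoroboron chelate F4. Aqueous NaOAc in THF opens F4 to 21. Ring A cannot undergo a Fries shift because it has no free position.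

Further compounds
F1 | step 9 | acetylfilicinic acid (2-acetyl-3,5-dihydroxy-4,4-dimethylcyclohexa-2,5-dien-1-one) | CC(=O)C1=C(O)C(C)(C)C(O)=CC1=O
F2 | step 9 | ortho-quinone methide (2-butanoyl-3-hydroxy-5-methoxy-4-methyl-6-methylidenecyclohexa-2,4-dien-1-one) | CCCC(=O)C1=C(O)C(C)=C(OC)C(=C)C1=O
F3 | step 8 | methoxyethynylzinc chloride | COC#C[Zn]Cl
F4 | step 11 | difluoroboron chelate of 21 (boron bridging the acetyl oxygen and the neighbouring ring B enol oxygen) | CC1=[O+][B-](F)(F)OC2=C1C(=O)C(Cc3c(OC)c(C)c(OC(C)=O)c(C(=O)CCC)c3OC(C)=O)=C(O)C2(C)C
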